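**Plan**

Positions follow the spiro[5.5]undecane numbering of obtusane: ring B = C1–C5 (Cl on C2; CH3 and Br on C3), spiro C6, ring A = C7–C11 (methylidene on C7, Br on C10, two CH3 on C11).
Retrosynthesis: C2–Cl and C3–Br go back to the C2=C3 alkene; C2=C3 is cut to a keto aldehyde (ring B opened); C7=CH2 goes back to C7=O; ring A is cut at C8–C9 together with C10–Br; C6–C11 is cut as an ester-enolate Claisen ([3,3]) bond.
Enabling feature: in ring A, C10 (CHBr) is bonded to the gem-dimethyl carbon C11 and stands 1,4 to the carbonyl-derived C7, so ring A is a masked 4-bromo-3,3-dimethylcyclohexanone. That is the ring obtained when the radical of a bromomethyl ketone closes 6-endo on a 1,1-dimethylallyl group and the ring radical takes up bromine.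
Forward: quaternary C6 is built first on an open chain, ring A closes second (step 7), the 3-oxobutyl arm is added and ring B closes third by carbonyl coupling (step 15), and the ring-B halogens are placed last.
Stereochemistry: C6 from an (S)-carbinol (asymmetric hydrogenation) relayed through a chelated dianion Claisen rearrangement and then oxidised away; C10 from equatorial bromine transfer trans to the axial ester; C3 from inverting bromide opening of an epoxide formed anti to C7; C2 from that epoxide face, retained in a bromonium-assisted OH→Cl exchange.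

Key step: step 7

Remark: the configuration at C3 of lactone 2 (C2 of 4, 5 and 6) is left open, because this carbon becomes the planar enolate carbon in step 3 and only the carbinol centre matters.

**Route**

Step 1
Reactants: 1 3-acetyloxolan-2-one (2-acetylbutyrolactone, racemic)
Product: 2 3-[(1S)-1-hydroxyethyl]oxolan-2-one (C3 epimers)
Conditions: H2 (50 atm), RuCl2[(S)-BINAP] (0.5 mol %), MeOH, 50 °C
Reagents that add atoms: none
Why: Noyori asymmetric hydrogenation of a β-keto ester: ketone and lactone carbonyl chelate ruthenium and the (S)-BINAP ligand should direct hydrogen to the face that gives the (S)-carbinol, while the labile lactone α-carbon needs no control.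

Step 2
Reactants: 2 3-[(1S)-1-hydroxyethyl]oxolan-2-one; 3 1-bromo-3-methylbut-2-ene (prenyl bromide)
Product: 6 3-methylbut-2-en-1-yl (3S)-2-[2-(tert-butyldiphenylsilyloxy)ethyl]-3-hydroxybutanoate, via potassium hydroxy carboxylate 4 (not isolated), via prenyl dihydroxy ester 5 (not isolated)
Conditions: KOH (1.0 equiv), MeOH–H2O, 0 → 25 °C, evaporate; prenyl bromide 3, DMF, 25 °C; then t-BuPh2SiCl, imidazole, 0 → 25 °C
Reagents that add atoms: potassium hydroxide, [K+].[OH-]; tert-butyl(chloro)diphenylsilane, CC(C)(C)[Si](Cl)(c1ccccc1)c1ccccc1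
Why: Saponification of the γ-lactone followed by carboxylate O-alkylation (SN2 on the allylic bromide) gives the prenyl ester without touching the alcohols, and selective silylation of the primary alcohol, much faster than that of the hindered secondary one, then blocks relactonisation.

Step 3
Reactants: 6 3-methylbut-2-en-1-yl (3S)-2-[2-(tert-butyldiphenylsilyloxy)ethyl]-3-hydroxybutanoate
Product: 8 (2S,3S)-2-[2-(tert-butyldiphenylsilyloxy)ethyl]-3-hydroxy-2-(2-methylbut-3-en-2-yl)butanoic acid, via dilithium alkoxide enolate 7 (not isolated)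
Conditions: LiN(i-Pr)2 (2.3 equiv), THF, −78 → 50 °C; then aq. HCl, 0 °C
Reagents that add atoms: none
Why: Dianionic Ireland–Claisen ([3,3]-sigmatropic) rearrangement: the lithium alkoxide holds the enolate in a six-membered chelate of fixed geometry, and the dimethyl-substituted allyl terminus should bond to the enolate face opposite the carbinol methyl group (the facial rule of Fráter–Seebach alkylations), which sets the quaternary (2S) centre beside the new CMe2 carbon; a C2 epimer would be a diastereomer of 8 and separable before step 5.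

Step 4
Reactants: 8 (2S,3S)-2-[2-(tert-butyldiphenylsilyloxy)ethyl]-3-hydroxy-2-(2-methylbut-3-en-2-yl)butanoic acid
Product: 9 methyl (2S,3S)-2-[2-(tert-butyldiphenylsilyloxy)ethyl]-3-hydroxy-2-(2-methylbut-3-en-2-yl)butanoate
Conditions: MeI, K2CO3, DMF, 25 °C
Reagents that add atoms: iodomethane, CI
Why: Carboxylate alkylation (SN2 on iodomethane) esterifies the hindered acid without touching the secondary alcohol, and it must precede the oxidation because the free β-keto acid would decarboxylate.

Step 5
Reactants: 9 methyl (2S,3S)-2-[2-(tert-butyldiphenylsilyloxy)ethyl]-3-hydroxy-2-(2-methylbut-3-en-2-yl)butanoate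
Product: 10 methyl (2S)-2-acetyl-2-[2-(tert-butyldiphenylsilyloxy)ethyl]-3,3-dimethylpent-4-enoate
Conditions: Dess–Martin periodinane, NaHCO3, CH2Cl2, 25 °C
Reagents that add atoms: none
Why: Dess–Martin oxidation turns the hindered secondary alcohol into the methyl ketone under near-neutral conditions, removing the relay stereocentre and leaving a β-keto ester that cannot enolise toward the quaternary carbon.

Step 6
Reactants: 10 methyl (2S)-2-acetyl-2-[2-(tert-butyldiphenylsilyloxy)ethyl]-3,3-dimethylpent-4-enoate
Product: 12 methyl (2S)-2-(2-bromoacetyl)-2-[2-(tert-butyldiphenylsilyloxy)ethyl]-3,3-dimethylpent-4-enoate, via trimethylsilyl enol ether 11 (not isolated)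
Conditions: Me3SiOTf, Et3N, CH2Cl2, 0 °C; then N-bromosuccinimide, THF, −78 → 0 °C
Reagents that add atoms: N-bromosuccinimide, O=C1CCC(=O)N1Br
Why: Soft enolisation can occur only at the methyl group, so the silyl enol ether forms regiospecifically and is brominated by N-bromosuccinimide (electrophilic α-bromination of a silyl enol ether) far faster than the neopentylic vinyl group reacts.

Step 7
Reactants: 12 methyl (2S)-2-(2-bromoacetyl)-2-[2-(tert-butyldiphenylsilyloxy)ethyl]-3,3-dimethylpent-4-enoate
Product: 13 methyl (1S,3R)-3-bromo-1-[2-(tert-butyldiphenylsilyloxy)ethyl]-2,2-dimethyl-6-oxocyclohexane-1-carboxylate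
Conditions: CuBr (10 mol %), tris(2-pyridylmethyl)amine (10 mol %), azobis(isobutyronitrile) (10 mol %), 1,2-dichloroethane (0.02 M), 80 °C, degassed
Reagents that add atoms: none
Why: CuBr with tris(2-pyridylmethyl)amine (monovalent copper) abstracts bromine from the bromomethyl ketone, the electrophilic α-keto radical adds to the terminal carbon of the vinyl group, and the secondary ring radical takes bromine back from the CuBr2 complex (divalent copper), so the neopentylic C–Br bond forms without SN2 or bromonium chemistry. The closest known reactions are copper-catalysed halogen atom-transfer radical cyclisations of α-halo carbonyl compounds and the 6-endo iodine-transfer cyclisation of 1-iodohex-5-en-2-ones. Ring A closes in the 6-endo-trig mode, preferred over 5-exo because the carbonyl lies inside the forming ring and the internal alkene carbon is neopentylic. The new CHBr centre is controlled by the quaternary carbon: in the chair the smaller ester should sit axial and the silyloxyethyl arm equatorial, and bromine is delivered equatorially, that is trans to the ester and cis to the arm (3R). The step needs 6-endo regioselectivity, this diastereoselectivity and a product that is not re-activated; the 2-oxohexenyl topology, the size difference of the two groups on the quaternary carbon and the inertness of an unactivated secondary bromide toward CuBr secure them, the diastereoselectivity being the least certain.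

Step 8
Reactants: 13 methyl (1S,3R)-3-bromo-1-[2-(tert-butyldiphenylsilyloxy)ethyl]-2,2-dimethyl-6-oxocyclohexane-1-carboxylate
Product: 14 methyl (1R,3R)-3-bromo-1-[2-(tert-butyldiphenylsilyloxy)ethyl]-2,2-dimethyl-6-methylidenecyclohexane-1-carboxylate
Conditions: Zn, CH2Br2, TiCl4, THF–CH2Cl2, 0 → 25 °C
Reagents that add atoms: dibromomethane, BrCBr
Why: Lombardo methylenation converts hindered, enolisable ketones into methylidene groups without base, which spares the ester and avoids the 1,3-elimination to a cyclopropane that a 4-bromocyclohexanone would suffer under Wittig conditions (the descriptor at C1 changes only through ligand priorities).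

Step 9
Reactants: 14 methyl (1R,3R)-3-bromo-1-[2-(tert-butyldiphenylsilyloxy)ethyl]-2,2-dimethyl-6-methylidenecyclohexane-1-carboxylate
Product: 15 [(1R,3R)-3-bromo-1-[2-(tert-butyldiphenylsilyloxy)ethyl]-2,2-dimethyl-6-methylidenecyclohexyl]methanol
Conditions: i-Bu2AlH (3 equiv), CH2Cl2, −78 → 0 °C
Reagents that add atoms: none
Why: Aluminium hydride reduction of the neopentylic ester gives the primary alcohol, while the unactivated secondary bromide, the alkene and the silyl ether are not attacked by i-Bu2AlH.

Step 10
Reactants: 15 [(1R,3R)-3-bromo-1-[2-(tert-butyldiphenylsilyloxy)ethyl]-2,2-dimethyl-6-methylidenecyclohexyl]methanol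
Product: 16 (1R,3R)-3-bromo-1-[2-(tert-butyldiphenylsilyloxy)ethyl]-2,2-dimethyl-6-methylidenecyclohexane-1-carbaldehyde
Conditions: Dess–Martin periodinane, NaHCO3, CH2Cl2, 25 °C
Reagents that add atoms: none
Why: Dess–Martin oxidation stops cleanly at the aldehyde, which is non-enolisable and therefore configurationally and chemically robust.

Step 11
Reactants: 16 (1R,3R)-3-bromo-1-[2-(tert-butyldiphenylsilyloxy)ethyl]-2,2-dimethyl-6-methylidenecyclohexane-1-carbaldehyde; 17 dimethyl (2-oxopropyl)phosphonate
Product: 18 (3E)-4-[(1R,3R)-3-bromo-1-[2-(tert-butyldiphenylsilyloxy)ethyl]-2,2-dimethyl-6-methylidenecyclohexyl]but-3-en-2-one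
Conditions: LiCl, i-Pr2NEt, MeCN, 25 → 50 °C
Reagents that add atoms: none
Why: Horner–Wadsworth–Emmons olefination under Masamune–Roush conditions adds the three-carbon ketone unit as the (E)-enone, and since the aldehyde has no α-hydrogen the gentle heating needed to overcome its hindrance is harmless.

Step 12
Reactants: 18 (3E)-4-[(1R,3R)-3-bromo-1-[2-(tert-butyldiphenylsilyloxy)ethyl]-2,2-dimethyl-6-methylidenecyclohexyl]but-3-en-2-one
Product: 19 4-[(1S,3R)-3-bromo-1-[2-(tert-butyldiphenylsilyloxy)ethyl]-2,2-dimethyl-6-methylidenecyclohexyl]butan-2-one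
Conditions: [(Ph3P)CuH]6, H2O, benzene, 25 °C
Reagents that add atoms: none
Why: Stryker conjugate reduction with the copper hydride [(Ph3P)CuH]6 saturates only the enone C=C, leaving the ketone, the isolated 1,1-disubstituted alkene and the alkyl bromide (the C1 descriptor changes only through ligand priorities).

Step 13
Reactants: 19 4-[(1S,3R)-3-bromo-1-[2-(tert-butyldiphenylsilyloxy)ethyl]-2,2-dimethyl-6-methylidenecyclohexyl]butan-2-one
Product: 20 4-[(1S,3R)-3-bromo-1-(2-hydroxyethyl)-2,2-dimethyl-6-methylidenecyclohexyl]butan-2-one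
Conditions: Bu4NF, THF, 0 → 25 °C
Reagents that add atoms: none
Why: Fluoride-induced desilylation frees the primary alcohol, and the bromine is now remote from any enolisable carbonyl so the basic fluoride cannot trigger elimination or cyclopropane formation.

Step 14
Reactants: 20 4-[(1S,3R)-3-bromo-1-(2-hydroxyethyl)-2,2-dimethyl-6-methylidenecyclohexyl]butan-2-one
Product: 21 2-[(1S,3R)-3-bromo-2,2-dimethyl-6-methylidene-1-(3-oxobutyl)cyclohexyl]acetaldehyde
Conditions: Dess–Martin periodinane, NaHCO3, CH2Cl2, 0 °C
Reagents that add atoms: none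
Why: Buffered Dess–Martin oxidation gives the aldehyde, which is used at once to avoid intramolecular aldol reaction with the methyl ketone.

Step 15
Reactants: 21 2-[(1S,3R)-3-bromo-2,2-dimethyl-6-methylidene-1-(3-oxobutyl)cyclohexyl]acetaldehyde
Product: 22 (6S,10R)-10-bromo-3,11,11-trimethyl-7-methylidenespiro[5.5]undec-2-ene
Conditions: TiCl3(DME)1.5, Zn–Cu couple, DME, reflux, slow addition at high dilution
Reagents that add atoms: none
Why: Intramolecular McMurry coupling of a 1,6-keto aldehyde on the titanium formed from TiCl3(DME)1.5 and Zn–Cu (zerovalent titanium) closes the six-membered ring B as the trisubstituted C2=C3 alkene, and isolated alkenes and unactivated alkyl halides are tolerated by this reagent.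

Step 16
Reactants: 22 (6S,10R)-10-bromo-3,11,11-trimethyl-7-methylidenespiro[5.5]undec-2-ene
Product: 23 (2S,3R,6S,10R)-10-bromo-2,3-epoxy-3,11,11-trimethyl-7-methylidenespiro[5.5]undecane
Conditions: mCPBA (1.05 equiv), NaHCO3, CH2Cl2, −20 → 0 °C
Reagents that add atoms: 3-chloroperoxybenzoic acid, OOC(=O)c1cccc(Cl)c1
Why: Prilezhaev epoxidation should select the electron-richer trisubstituted ring alkene over the hindered 1,1-disubstituted methylidene and should occur anti to C7, which stands axial on ring B with its methylidene group over the C1–C2 edge, so the oxygen ends syn to C11.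

Step 17
Reactants: 23 (2S,3R,6S,10R)-10-bromo-2,3-epoxy-3,11,11-trimethyl-7-methylidenespiro[5.5]undecane
Product: 24 (2S,3S,6S,10R)-3,10-dibromo-3,11,11-trimethyl-7-methylidenespiro[5.5]undecan-2-ol
Conditions: 48% aq. HBr (1.2 equiv), Et2O, −20 → 0 °C
Reagents that add atoms: hydrogen bromide, Br
Why: Acid-mediated epoxide opening (borderline SN2): bromide attacks the protonated epoxide at the tertiary carbon C3 with inversion, the secondary carbon C2 being in addition screened on that face by the methylidene group, which gives the trans bromohydrin with the tertiary bromide in the configuration of the target.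

Step 18
Reactants: 24 (2S,3S,6S,10R)-3,10-dibromo-3,11,11-trimethyl-7-methylidenespiro[5.5]undecan-2-ol
Product: 27 obtusane [(2S,3S,6S,10R)-3,10-dibromo-2-chloro-3,11,11-trimethyl-7-methylidenespiro[5.5]undecane], via secondary triflate 25 (not isolated), via transposed diaxial bromochloride 26 (not isolated)
Conditions: Tf2O, 2,6-lutidine, CH2Cl2, −78 °C; then Bu4NCl, −78 → 40 °C
Reagents that add atoms: tetrabutylammonium chloride, CCCC[N+](CCCC)(CCCC)CCCC.[Cl-]
Why: Nucleophilic substitution with neighbouring-group participation: the trans β-bromine displaces the triflate to give a bromonium ion that chloride opens with overall retention at C2 (direct SN2 inversion is blocked by the axial C7 substituent); opening at the tertiary carbon gives the strained diaxial, halogen-transposed isomer 26, which should re-ionise through the same bromonium ion (diaxial-to-diequatorial rearrangement of vicinal dihalides) and end as the diequatorial trans isomer 27.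

**Compound list**

1 | 3-acetyloxolan-2-one (2-acetylbutyrolactone, racemic) | CC(=O)C1CCOC1=O | starting material
2 | 3-[(1S)-1-hydroxyethyl]oxolan-2-one (C3 epimers) | C[C@H](O)C1CCOC1=O | intermediate
3 | 1-bromo-3-methylbut-2-ene (prenyl bromide) | CC(C)=CCBr | starting material
4 | potassium (3S)-3-hydroxy-2-(2-hydroxyethyl)butanoate (C2 epimers) | C[C@H](O)C(CCO)C(=O)[O-].[K+] | intermediate
5 | 3-methylbut-2-en-1-yl (3S)-3-hydroxy-2-(2-hydroxyethyl)butanoate (C2 epimers) | C[C@H](O)C(CCO)C(=O)OCC=C(C)C | intermediate
6 | 3-methylbut-2-en-1-yl (3S)-2-[2-(tert-butyldiphenylsilyloxy)ethyl]-3-hydroxybutanoate (C2 epimers) | C[C@H](O)C(CCO[Si](c1ccccc1)(c1ccccc1)C(C)(C)C)C(=O)OCC=C(C)C | intermediate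
7 | dilithium alkoxide enolate of 6 (enolate oxygen cis to the carbinol carbon) | [Li+].[Li+].C[C@H]([O-])/C(CCO[Si](c1ccccc1)(c1ccccc1)C(C)(C)C)=C(\[O-])OCC=C(C)C | intermediate
8 | (2S,3S)-2-[2-(tert-butyldiphenylsilyloxy)ethyl]-3-hydroxy-2-(2-methylbut-3-en-2-yl)butanoic acid | C=CC(C)(C)[C@]([C@H](C)O)(CCO[Si](c1ccccc1)(c1ccccc1)C(C)(C)C)C(=O)O | intermediate
9 | methyl (2S,3S)-2-[2-(tert-butyldiphenylsilyloxy)ethyl]-3-hydroxy-2-(2-methylbut-3-en-2-yl)butanoate | C=CC(C)(C)[C@]([C@H](C)O)(CCO[Si](c1ccccc1)(c1ccccc1)C(C)(C)C)C(=O)OC | intermediate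
10 | methyl (2S)-2-acetyl-2-[2-(tert-butyldiphenylsilyloxy)ethyl]-3,3-dimethylpent-4-enoate | C=CC(C)(C)[C@](C(C)=O)(CCO[Si](c1ccccc1)(c1ccccc1)C(C)(C)C)C(=O)OC | intermediate
11 | methyl (2S)-2-[2-(tert-butyldiphenylsilyloxy)ethyl]-3,3-dimethyl-2-[1-(trimethylsilyloxy)ethenyl]pent-4-enoate | C=CC(C)(C)[C@](C(=C)O[Si](C)(C)C)(CCO[Si](c1ccccc1)(c1ccccc1)C(C)(C)C)C(=O)OC | intermediate
12 | methyl (2S)-2-(2-bromoacetyl)-2-[2-(tert-butyldiphenylsilyloxy)ethyl]-3,3-dimethylpent-4-enoate | C=CC(C)(C)[C@](C(=O)CBr)(CCO[Si](c1ccccc1)(c1ccccc1)C(C)(C)C)C(=O)OC | intermediate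
13 | methyl (1S,3R)-3-bromo-1-[2-(tert-butyldiphenylsilyloxy)ethyl]-2,2-dimethyl-6-oxocyclohexane-1-carboxylate | O=C1CC[C@@H](Br)C(C)(C)[C@]1(CCO[Si](c1ccccc1)(c1ccccc1)C(C)(C)C)C(=O)OC | intermediate
14 | methyl (1R,3R)-3-bromo-1-[2-(tert-butyldiphenylsilyloxy)ethyl]-2,2-dimethyl-6-methylidenecyclohexane-1-carboxylate | C=C1CC[C@@H](Br)C(C)(C)[C@]1(CCO[Si](c1ccccc1)(c1ccccc1)C(C)(C)C)C(=O)OC | intermediate
15 | [(1R,3R)-3-bromo-1-[2-(tert-butyldiphenylsilyloxy)ethyl]-2,2-dimethyl-6-methylidenecyclohexyl]methanol | C=C1CC[C@@H](Br)C(C)(C)[C@]1(CCO[Si](c1ccccc1)(c1ccccc1)C(C)(C)C)CO | intermediate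
16 | (1R,3R)-3-bromo-1-[2-(tert-butyldiphenylsilyloxy)ethyl]-2,2-dimethyl-6-methylidenecyclohexane-1-carbaldehyde | C=C1CC[C@@H](Br)C(C)(C)[C@]1(CCO[Si](c1ccccc1)(c1ccccc1)C(C)(C)C)C=O | intermediate
17 | dimethyl (2-oxopropyl)phosphonate | COP(=O)(CC(C)=O)OC | starting material
18 | (3E)-4-[(1R,3R)-3-bromo-1-[2-(tert-butyldiphenylsilyloxy)ethyl]-2,2-dimethyl-6-methylidenecyclohexyl]but-3-en-2-one | C=C1CC[C@@H](Br)C(C)(C)[C@]1(CCO[Si](c1ccccc1)(c1ccccc1)C(C)(C)C)/C=C/C(C)=O | intermediate
19 | 4-[(1S,3R)-3-bromo-1-[2-(tert-butyldiphenylsilyloxy)ethyl]-2,2-dimethyl-6-methylidenecyclohexyl]butan-2-one | C=C1CC[C@@H](Br)C(C)(C)[C@]1(CCO[Si](c1ccccc1)(c1ccccc1)C(C)(C)C)CCC(C)=O | intermediate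
20 | 4-[(1S,3R)-3-bromo-1-(2-hydroxyethyl)-2,2-dimethyl-6-methylidenecyclohexyl]butan-2-one | C=C1CC[C@@H](Br)C(C)(C)[C@]1(CCO)CCC(C)=O | intermediate
21 | 2-[(1S,3R)-3-bromo-2,2-dimethyl-6-methylidene-1-(3-oxobutyl)cyclohexyl]acetaldehyde | C=C1CC[C@@H](Br)C(C)(C)[C@]1(CC=O)CCC(C)=O | intermediate
22 | (6S,10R)-10-bromo-3,11,11-trimethyl-7-methylidenespiro[5.5]undec-2-ene | C=C1CC[C@@H](Br)C(C)(C)[C@]12CCC(C)=CC2 | intermediate
23 | (2S,3R,6S,10R)-10-bromo-2,3-epoxy-3,11,11-trimethyl-7-methylidenespiro[5.5]undecane (oxygen syn to C11) | C=C1CC[C@@H](Br)C(C)(C)[C@]12CC[C@@]3(C)O[C@H]3C2 | intermediate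
24 | (2S,3S,6S,10R)-3,10-dibromo-3,11,11-trimethyl-7-methylidenespiro[5.5]undecan-2-ol | C=C1CC[C@@H](Br)C(C)(C)[C@]12CC[C@](C)(Br)[C@@H](O)C2 | intermediate
25 | (2S,3S,6S,10R)-3,10-dibromo-3,11,11-trimethyl-7-methylidenespiro[5.5]undecan-2-yl trifluoromethanesulfonate | C=C1CC[C@@H](Br)C(C)(C)[C@]12CC[C@](C)(Br)[C@@H](OS(=O)(=O)C(F)(F)F)C2 | intermediate
26 | (2R,3R,6S,10R)-2,10-dibromo-3-chloro-3,11,11-trimethyl-7-methylidenespiro[5.5]undecane | C=C1CC[C@@H](Br)C(C)(C)[C@]12CC[C@@](C)(Cl)[C@H](Br)C2 | intermediate
27 | obtusane, (2S,3S,6S,10R)-3,10-dibromo-2-chloro-3,11,11-trimethyl-7-methylidenespiro[5.5]undecane | C=C1CC[C@@H](Br)C(C)(C)[C@]12CC[C@](C)(Br)[C@@H](Cl)C2 | target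

**Step count and risks**

Total step count: 18. Longest linear sequence: 18 steps (1 → 27); 3 and 17 are commercial and enter without steps of their own.

The three steps most likely to fail, in descending order of risk:

Step 18. In the chair of 24 the bromine on C3 is gauche, not anti, to the C2–O bond, so bridging needs a twist conformer. Ionisation of the triflate may instead be accompanied by a 1,2-shift of the C3 methyl group or of the C3–C4 ring bond, or by elimination. The halogen-transposed isomer may also persist instead of funnelling to 27. The fallback replaces ionisation through a bridged ion by front-side collapse of a chlorosulfite, a known stereoretentive chlorination of cyclic secondary alcohols. It sets out from 24: SOCl2 in CH2Cl2 at 0 °C would give (2S,3S,6S,10R)-3,10-dibromo-3,11,11-trimethyl-7-methylidenespiro[5.5]undecan-2-yl chlorosulfite F1, and a catalytic amount of TiCl4 at 0 °C would then deliver chloride to the face the oxygen occupied, with loss of sulfur dioxide. It comes back to the route at 27.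

Step 7. The α-keto radical may be reduced by CuBr to an enolate before it cyclises (returning 10), may abstract hydrogen from the OCH2 group by 1,5-transfer, or may close 5-exo. Bromine transfer to the ring radical may also occur with poor facial selectivity. The fallback separates ring closure from C–Br formation by a degenerative xanthate transfer, which gives the radical a long chain lifetime and uses no reductant. It sets out from 12: EtOCS2K in acetone at 0 °C would give methyl (2S)-2-[2-(tert-butyldiphenylsilyloxy)ethyl]-2-{2-[(ethoxycarbonothioyl)sulfanyl]acetyl}-3,3-dimethylpent-4-enoate F2. Dilauroyl peroxide in refluxing 1,2-dichloroethane would then effect the 6-endo xanthate-transfer cyclisation to methyl (1S)-1-[2-(tert-butyldiphenylsilyloxy)ethyl]-3-[(ethoxycarbonothioyl)sulfanyl]-2,2-dimethyl-6-oxocyclohexane-1-carboxylate F3. Radical xanthate-to-bromide exchange with ethyl 2-bromo-2-methylpropanoate (di-tert-butyl peroxide, chlorobenzene, reflux) would replace the xanthate by bromine, the C3 epimers being separated at this point. The fallback comes back to the route at 13.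

Step 3. The hindered dianion may lose prenyl alkoxide (ketene formation) faster than it rearranges, and the facial preference of the chelate may be weak for a tetrasubstituted enolate and a disubstituted allyl terminus.

**Further compounds**

F1 | step 18 | (2S,3S,6S,10R)-3,10-dibromo-3,11,11-trimethyl-7-methylidenespiro[5.5]undecan-2-yl chlorosulfite | C=C1CC[C@@H](Br)C(C)(C)[C@]12CC[C@](C)(Br)[C@@H](OS(Cl)=O)C2
F2 | step 7 | methyl (2S)-2-[2-(tert-butyldiphenylsilyloxy)ethyl]-2-{2-[(ethoxycarbonothioyl)sulfanyl]acetyl}-3,3-dimethylpent-4-enoate | C=CC(C)(C)[C@](C(=O)CSC(=S)OCC)(CCO[Si](c1ccccc1)(c1ccccc1)C(C)(C)C)C(=O)OC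
F3 | step 7 | methyl (1S)-1-[2-(tert-butyldiphenylsilyloxy)ethyl]-3-[(ethoxycarbonothioyl)sulfanyl]-2,2-dimethyl-6-oxocyclohexane-1-carboxylate (C3 epimers) | O=C1CCC(SC(=S)OCC)C(C)(C)[C@]1(CCO[Si](c1ccccc1)(c1ccccc1)C(C)(C)C)C(=O)OC
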